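In a one-step world every free monomer would have ended in chains, so what I wanted from the amber flask was the number that says how far it fell short of that world.

all flasks: free monomer 0.050 M
- amber: transfer agent 0.50 mM; initiator 5 mol%; temperature 70 °C; the very flask that is asked about, followed so far
- grey: transfer agent 0.50 mM; initiator 3.4 mol%; temperature 76 °C; run made earlier
- flask: transfer agent 0.500 mM; initiator 5 mol%; temperature 70 °C; time 6.0 h

| run | time / min | monomer in chains / % | free monomer / % |
|---|---|---|---|
| amber | 25.0 | 72.7 | 0 |
| amber | 40.0 | 70.4 | 0.9 |
| amber | 50.0 | 71.5 | 1.0 |
| amber | 80.0 | 73.0 | 0 |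
| amber | 120 | 70.0 | 0 |
| amber | 180 | 70.4 | 0 |
| amber | 300 | 71.6 | 0.1 |
| grey | 1.00 | 59.9 | 7.6 |
| grey | 1.50 | 63.6 | 1.6 |
| grey | 2.50 | 66.4 | 2.9 |
| grey | 4.00 | 68.2 | 0.4 |
| grey | 6.00 | 67.1 | 0 |
| grey | 10.0 | 66.7 | 0 |
| grey | 15.0 | 67.8 | 1.1 |

(standard deviation of a reading: 1 percentage point)

- noon: at 6.0 h raise the temperature by 20 K, then wait 3.0 h
- midnight: at 6.0 h take out 90% of the monomer in chains then present, then wait 3.0 h
- dusk: change nothing and wait 3.0 h more
- summer: at 6.0 h add initiator, 100% of the amount charged, then wait 3.0 h

- monomer in chains that was removed still counts
- additions bring no volume worth counting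

- monomer in chains, in percent of the free monomer first charged, at 6.0 h
- what to do for the largest gain in monomer in chains; "none" if nothing gains more than 2 percentage points (noon / midnight / dusk / summer / none)
- monomer in chains present, with what was taken out counted in, in percent of the free monomer first charged, after noon
- monomer in chains present, with what was taken out counted in, in percent of the free monomer first charged, after midnight

1. The first rung, read in the grey run, was the loss. In the grey run at 1.00 min, chains read 59.9% and free monomer 7.6%, so 32.5% of the charge stood in neither column. The grey plateau from 4.00 min on averaged 67.5%, which left a final shortfall of 32.5%. Within the scatter the grey shortfall already stood at its final size while chains still grew, and I read this as the crossing after which the free monomer still there went to chains.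

2. The next rung was the plateau. The amber flask was flat by 25.0 min, with free monomer at 1.0% or less, and its readings averaged 71.4%. I therefore carried the split, a selectivity factor: charge ending in chains per unit of charge lost, 2.49 for amber and 2.07 for grey.

3. I laid that difference between the two readings on initiator, a guess because temperature changed too, and on that guess the split went as initiator to the power 0.479.

4. The last rung was the wait, since 6.0 h lay far beyond 25.0 min, by which the amber split already read finished. I committed to 71.4% at that time and after noon and midnight alike, and to none as the best option.

The forecast gave 71.4% (70.5% to 72.3%), none as best and 72% after midnight, but parted from my reckoning with 60% after noon, from what it called “a temperature-dependent partition”.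

The flask gave 71.2%, 71.2% after noon and 71.2% after midnight, with none as best.

    2 free monomer → homo dimer (k = 0.168 M⁻¹ s⁻¹, Ea = 58.0 kJ mol⁻¹)
    living end + transfer agent → dead chain (kL = 3.11 M⁻¹ s⁻¹, Ea = 55.0 kJ mol⁻¹)
    2 initiator ⇌ resting dimer (K = 199 M⁻¹, k = 1.72 M⁻¹ s⁻¹, Ea = 65.0 kJ mol⁻¹, ΔH = −50.0 kJ mol⁻¹)
    free monomer + initiator → living end + monomer in chains (k = 0.386 M⁻¹ s⁻¹, Ea = 75.0 kJ mol⁻¹)
    free monomer + living end → monomer in chains + living end, rate k5*[living end]*[free monomer] (k = 39.9 M⁻¹ s⁻¹, Ea = 53.0 kJ mol⁻¹)
    (constants at 70 °C)

The run without the homo dimer step ended at 100% against 71.2%, so that step is the main reason for the shortfall. Chains over homo dimer at 360 min in this flask gave a split of 2.47, and free monomer then stood at 0%, so noon and midnight met a finished split.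

For the neighbour with 12 mol% initiator, my carried split and its guessed power gave 3.79, which means 79.1% in chains as an estimate. The computed neighbour gave 79.8%.

All runs are simulated for substances that don't exist; the scatter is artificial.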